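**Plan**

- Numbering: the heptane chain runs from the catechol-side benzylic carbon (C1) to the guaiacyl-side benzylic carbon (C7).
- Enabling feature: the C3 ketone and C5 carbinol form a β-hydroxy ketone, which is the unmasked form of a 3,5-disubstituted 2-isoxazoline whose C=N carbon is C3 and whose O-bearing ring carbon is C5.
- Retrosynthesis: remove the three O-benzyl groups, close the N–O ring over C3/C5, cut C6–C7 (as a C6=C7 Wittig alkene), then cut C3–C4 and C5–O to a nitrile oxide (C1–C3 with the catechol ring) and allyl alcohol (C4–C6).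
- Forward: the isoxazoline, the only ring made, is closed first by the [3+2] cycloaddition. Its CH2OH (C6) is oxidised and olefinated with the guaiacyl ylide (C7), Raney Ni opens the ring and saturates C6=C7, and hydrogenolysis frees the phenols.
- Stereochemistry: the single stereocentre C5 is set in the cycloaddition by (S,S)-diisopropyl tartrate on zinc. (5S) in the ring becomes (5R) in the target only through a change of CIP priorities, since no bond to C5 is broken.

Key step: step 8

Assumption: the sense of induction established for the tartrate/zinc cycloaddition of aryl nitrile oxides to allyl alcohol, where the (R,R)-tartrate leads to the (5R)-5-(hydroxymethyl)isoxazoline, is taken to hold for the primary alkyl nitrile oxide, so the (S,S)-ester is specified; the alkene of 15 is carried as an E/Z mixture because it is saturated in step 11.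

**Route**

Step 1
Reactants: 1 4-(benzyloxy)-3-methoxybenzaldehyde (O-benzylvanillin)
Product: 2 [4-(benzyloxy)-3-methoxyphenyl]methanol
Conditions: NaBH4, MeOH, 0 °C
Reagents that add atoms: none
Why: Borohydride reduction of an aryl aldehyde to the benzylic alcohol is selective and leaves the benzyl and methyl ethers untouched.

Step 2
Reactants: 2 [4-(benzyloxy)-3-methoxyphenyl]methanol
Product: 3 1-(benzyloxy)-4-(chloromethyl)-2-methoxybenzene
Conditions: SOCl2, CH2Cl2, 0 °C to rt
Reagents that add atoms: thionyl chloride, O=S(Cl)Cl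
Why: Chlorodehydroxylation with thionyl chloride is facile at an electron-rich benzylic carbon (collapse of the chlorosulfite), and the aryl ethers should tolerate the HCl formed at or below room temperature.

Step 3
Reactants: 3 1-(benzyloxy)-4-(chloromethyl)-2-methoxybenzene
Product: 4 {[4-(benzyloxy)-3-methoxyphenyl]methyl}triphenylphosphonium chloride
Conditions: PPh3, toluene, reflux
Reagents that add atoms: triphenylphosphine, c1ccc(cc1)P(c1ccccc1)c1ccccc1
Why: SN2 quaternisation of triphenylphosphine by the benzylic chloride (phosphonium salt formation) should give a salt that precipitates from hot toluene and is purified by filtration.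

Step 4
Reactants: 5 3-(3,4-dihydroxyphenyl)propanoic acid (dihydrocaffeic acid)
Product: 6 benzyl 3-[3,4-bis(benzyloxy)phenyl]propanoate
Conditions: BnBr (3.5 equiv), K2CO3, DMF, 60 °C
Reagents that add atoms: benzyl bromide, BrCc1ccccc1
Why: Williamson O-alkylation of both phenoxides together with carboxylate alkylation should perbenzylate the acid in one operation, the ester being the handle for the next reduction.

Step 5
Reactants: 6 benzyl 3-[3,4-bis(benzyloxy)phenyl]propanoate
Product: 7 3-[3,4-bis(benzyloxy)phenyl]propanal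
Conditions: i-Bu2AlH (1.05 equiv), CH2Cl2, −78 °C; aq. KNaC4H4O6 (potassium sodium tartrate) work-up
Reagents that add atoms: none
Why: Partial ester reduction with i-Bu2AlH at −78 °C stops at the aldehyde because the tetrahedral aluminium hemiacetal survives until aqueous work-up, and the benzyl ethers are inert to the hydride.

Step 6
Reactants: 7 3-[3,4-bis(benzyloxy)phenyl]propanal
Product: 8 3-[3,4-bis(benzyloxy)phenyl]propanal oxime (E/Z mixture)
Conditions: NH2OH·HCl, NaOAc, EtOH/H2O, rt
Reagents that add atoms: hydroxylamine hydrochloride, NO.Cl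
Why: Oxime formation by condensation of the aldehyde with hydroxylamine is fast under acetate buffering, and both oxime isomers converge on the same hydroximoyl chloride.

Step 7
Reactants: 8 3-[3,4-bis(benzyloxy)phenyl]propanal oxime
Product: 9 3-[3,4-bis(benzyloxy)phenyl]-N-hydroxypropanimidoyl chloride
Conditions: NCS (1.05 equiv), DMF, 0 °C to rt; used crude at once
Reagents that add atoms: N-chlorosuccinimide, O=C1CCC(=O)N1Cl
Why: Electrophilic chlorination of the aldoxime carbon by NCS in DMF (hydroximoyl chloride synthesis) should outpace chlorination of the dialkoxyarene, and immediate use avoids the poor shelf life of alkyl hydroximoyl chlorides.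

Step 8
Reactants: 9 3-[3,4-bis(benzyloxy)phenyl]-N-hydroxypropanimidoyl chloride; 10 prop-2-en-1-ol (allyl alcohol)
Product: 12 [(5S)-3-{2-[3,4-bis(benzyloxy)phenyl]ethyl}-4,5-dihydro-1,2-oxazol-5-yl]methanol, via nitrile oxide 11 (not isolated)
Conditions: 10 (1.0 equiv), Et2Zn (1.0 equiv), (S,S)-diisopropyl tartrate (1.0 equiv), Et2Zn (1.0 equiv), then 9 added slowly; CHCl3 with a little 1,4-dioxane, 0 °C; aq. NH4Cl work-up
Reagents that add atoms: none
Why: Et2Zn turns allyl alcohol into its zinc alkoxide, which the tartrate diol binds, and the second ethylzinc unit on the tartrate deprotonates 9 and takes up its chloride, so that nitrile oxide 11 is released already coordinated beside the allyl alkoxide on a tartrate-bridged dizinc template. A concerted suprafacial 1,3-dipolar cycloaddition then joins the nitrile oxide carbon (C3) to the terminal alkene carbon (C4) and the nitrile oxide oxygen to the internal carbon (C5), closing the five-membered 4,5-dihydroisoxazole as an intermolecular [3+2] annulation in which both ring bonds form in one step. The closest known reaction type is the tartrate/zinc-mediated enantioselective nitrile oxide cycloaddition to allyl alcohol, established mainly for aryl nitrile oxides and applied here to a primary alkyl one. The single new stereocentre C5 is controlled by the (S,S)-tartrate, which exposes one face of the zinc-bound alkene to the zinc-bound dipole, the antipode of the ester that gives the (5R) series being chosen to reach (5S). The step needs regioselectivity for the 5-substituted ring, secured by the monosubstituted alkene and by delivery through the alkoxide, and enantiofacial selectivity, secured by keeping both partners on the template in non-coordinating CHCl3 at 0 °C. Slow addition of 9 keeps free nitrile oxide low, which also suppresses furoxan dimerisation, and the benzyl ethers are inert.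

Step 9
Reactants: 12 [(5S)-3-{2-[3,4-bis(benzyloxy)phenyl]ethyl}-4,5-dihydro-1,2-oxazol-5-yl]methanol
Product: 13 (5S)-3-{2-[3,4-bis(benzyloxy)phenyl]ethyl}-4,5-dihydro-1,2-oxazole-5-carbaldehyde
Conditions: Dess–Martin periodinane, CH2Cl2, 0 °C to rt; used crude
Reagents that add atoms: none
Why: Dess–Martin oxidation converts the primary alcohol to the aldehyde under neutral conditions without an amine base, so the α-oxygenated C5 stereocentre should not epimerise.

Step 10
Reactants: 13 (5S)-3-{2-[3,4-bis(benzyloxy)phenyl]ethyl}-4,5-dihydro-1,2-oxazole-5-carbaldehyde; 4 {[4-(benzyloxy)-3-methoxyphenyl]methyl}triphenylphosphonium chloride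
Product: 15 (5S)-5-{(E/Z)-2-[4-(benzyloxy)-3-methoxyphenyl]ethenyl}-3-{2-[3,4-bis(benzyloxy)phenyl]ethyl}-4,5-dihydro-1,2-oxazole, via phosphorus ylide 14 (not isolated)
Conditions: 4 (1.3 equiv), NaN(SiMe3)2 (1.2 equiv), THF, 0 °C; then 13, −78 °C to rt
Reagents that add atoms: none
Why: Wittig olefination with the semi-stabilised benzylic ylide 14, pre-formed with less base than salt and met by the aldehyde at −78 °C, forms C6=C7 without exposing the α-oxy aldehyde to free strong base, and the E/Z ratio is irrelevant because the alkene is hydrogenated next.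

Step 11
Reactants: 15 (5S)-5-{(E/Z)-2-[4-(benzyloxy)-3-methoxyphenyl]ethenyl}-3-{2-[3,4-bis(benzyloxy)phenyl]ethyl}-4,5-dihydro-1,2-oxazole
Product: 17 (5R)-7-[4-(benzyloxy)-3-methoxyphenyl]-1-[3,4-bis(benzyloxy)phenyl]-5-hydroxyheptan-3-one, via hydroxy imine 16 (not isolated)
Conditions: H2 (1 atm), Raney Ni, B(OH)3, MeOH/THF/H2O, rt
Reagents that add atoms: water, O
Why: Raney-nickel hydrogenolysis of the isoxazoline N–O bond gives β-hydroxy imine 16, which the boric-acid-buffered aqueous methanol should hydrolyse to the ketone before it can be reduced to the amine, while the same catalyst saturates the disubstituted styrenyl alkene; no bond to C5 is broken and the aryl benzyl ethers should largely survive at 1 atm and room temperature.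

Step 12
Reactants: 17 (5R)-7-[4-(benzyloxy)-3-methoxyphenyl]-1-[3,4-bis(benzyloxy)phenyl]-5-hydroxyheptan-3-one
Product: 18 (5R)-1-(3,4-dihydroxyphenyl)-5-hydroxy-7-(4-hydroxy-3-methoxyphenyl)heptan-3-one (CNP0094522.1)
Conditions: H2 (1 atm), Pd/C (10% Pd), EtOAc/MeOH, rt
Reagents that add atoms: none
Why: Pd/C-catalysed hydrogenolysis should cleave the three aryl benzyl ethers to toluene, while the dialkyl ketone and the secondary alcohol, no longer allylic or benzylic, are inert at 1 atm and room temperature.

**Compound list**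

1 | 4-(benzyloxy)-3-methoxybenzaldehyde | COc1cc(C=O)ccc1OCc1ccccc1 | starting material
2 | [4-(benzyloxy)-3-methoxyphenyl]methanol | COc1cc(CO)ccc1OCc1ccccc1 | intermediate
3 | 1-(benzyloxy)-4-(chloromethyl)-2-methoxybenzene | COc1cc(CCl)ccc1OCc1ccccc1 | intermediate
4 | {[4-(benzyloxy)-3-methoxyphenyl]methyl}triphenylphosphonium chloride | COc1cc(C[P+](c2ccccc2)(c2ccccc2)c2ccccc2)ccc1OCc1ccccc1.[Cl-] | intermediate
5 | 3-(3,4-dihydroxyphenyl)propanoic acid (dihydrocaffeic acid) | O=C(O)CCc1ccc(O)c(O)c1 | starting material
6 | benzyl 3-[3,4-bis(benzyloxy)phenyl]propanoate | O=C(OCc1ccccc1)CCc1ccc(OCc2ccccc2)c(OCc2ccccc2)c1 | intermediate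
7 | 3-[3,4-bis(benzyloxy)phenyl]propanal | O=CCCc1ccc(OCc2ccccc2)c(OCc2ccccc2)c1 | intermediate
8 | 3-[3,4-bis(benzyloxy)phenyl]propanal oxime (E/Z mixture) | ON=CCCc1ccc(OCc2ccccc2)c(OCc2ccccc2)c1 | intermediate
9 | 3-[3,4-bis(benzyloxy)phenyl]-N-hydroxypropanimidoyl chloride | ON=C(Cl)CCc1ccc(OCc2ccccc2)c(OCc2ccccc2)c1 | intermediate
10 | prop-2-en-1-ol (allyl alcohol) | C=CCO | starting material
11 | 3-[3,4-bis(benzyloxy)phenyl]propanenitrile oxide | [O-][N+]#CCCc1ccc(OCc2ccccc2)c(OCc2ccccc2)c1 | intermediate (not isolated)
12 | [(5S)-3-{2-[3,4-bis(benzyloxy)phenyl]ethyl}-4,5-dihydro-1,2-oxazol-5-yl]methanol | OC[C@@H]1CC(CCc2ccc(OCc3ccccc3)c(OCc3ccccc3)c2)=NO1 | intermediate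
13 | (5S)-3-{2-[3,4-bis(benzyloxy)phenyl]ethyl}-4,5-dihydro-1,2-oxazole-5-carbaldehyde | O=C[C@@H]1CC(CCc2ccc(OCc3ccccc3)c(OCc3ccccc3)c2)=NO1 | intermediate
14 | {[4-(benzyloxy)-3-methoxyphenyl]methylidene}triphenylphosphorane | COc1cc(C=P(c2ccccc2)(c2ccccc2)c2ccccc2)ccc1OCc1ccccc1 | intermediate (not isolated)
15 | (5S)-5-{(E/Z)-2-[4-(benzyloxy)-3-methoxyphenyl]ethenyl}-3-{2-[3,4-bis(benzyloxy)phenyl]ethyl}-4,5-dihydro-1,2-oxazole | COc1cc(C=C[C@@H]2CC(CCc3ccc(OCc4ccccc4)c(OCc4ccccc4)c3)=NO2)ccc1OCc1ccccc1 | intermediate
16 | (5R)-7-[4-(benzyloxy)-3-methoxyphenyl]-1-[3,4-bis(benzyloxy)phenyl]-3-iminoheptan-5-ol (chain numbered as in the target) | COc1cc(CC[C@@H](O)CC(=N)CCc2ccc(OCc3ccccc3)c(OCc3ccccc3)c2)ccc1OCc1ccccc1 | intermediate (not isolated)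
17 | (5R)-7-[4-(benzyloxy)-3-methoxyphenyl]-1-[3,4-bis(benzyloxy)phenyl]-5-hydroxyheptan-3-one | COc1cc(CC[C@@H](O)CC(=O)CCc2ccc(OCc3ccccc3)c(OCc3ccccc3)c2)ccc1OCc1ccccc1 | intermediate
18 | (5R)-1-(3,4-dihydroxyphenyl)-5-hydroxy-7-(4-hydroxy-3-methoxyphenyl)heptan-3-one | COc1cc(CC[C@@H](O)CC(=O)CCc2ccc(O)c(O)c2)ccc1O | target

**Step count and risks**

Total: 12 steps. Longest linear sequence: 9 steps (steps 4–12, from dihydrocaffeic acid 5); the three-step phosphonium branch (steps 1–3) joins at step 10.

Steps most likely to fail: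

1. Step 8. The primary alkyl nitrile oxide may dimerise to the furoxan or react away from the zinc template, lowering the yield or the enantiofacial selectivity, and the sense of induction may not carry over from the aryl series. The enantiomeric purity and absolute configuration of 12 should therefore be checked (chiral HPLC, MTPA esters) before it is carried on. Fallback with substrate control from the chiral pool: starting from 9, nitrile oxide 11 is generated by slow addition of Et3N in Et2O in the presence of (4S)-4-ethenyl-2,2-dimethyl-1,3-dioxolane F1. The inside-alkoxy effect should favour the erythro cycloadduct (5S)-3-{2-[3,4-bis(benzyloxy)phenyl]ethyl}-5-[(4R)-2,2-dimethyl-1,3-dioxolan-4-yl]-4,5-dihydro-1,2-oxazole F2, which is separated from the minor threo isomer by chromatography. Aqueous AcOH removes the acetonide to give the diol (1R)-1-[(5S)-3-{2-[3,4-bis(benzyloxy)phenyl]ethyl}-4,5-dihydro-1,2-oxazol-5-yl]ethane-1,2-diol F3, and NaIO4 glycol cleavage in THF/H2O returns to the route at aldehyde 13, so step 9 is not needed.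

2. Step 10. Enolisation of the α-oxy aldehyde under the basic ylide conditions would erode the configuration at C5, and base-induced opening of the isoxazoline could consume material. Fallback avoiding both the aldehyde and the alkene: starting from 12, tosylation (TsCl, Et3N, DMAP, CH2Cl2) gives [(5S)-3-{2-[3,4-bis(benzyloxy)phenyl]ethyl}-4,5-dihydro-1,2-oxazol-5-yl]methyl 4-methylbenzenesulfonate F4. Chloride 3 is converted with Mg in Et2O into [4-(benzyloxy)-3-methoxybenzyl]magnesium chloride F5. Copper-catalysed sp3–sp3 coupling of F4 with F5 (Li2CuCl4 cat., THF, −78 to 0 °C) should give the saturated isoxazoline (5R)-5-{2-[4-(benzyloxy)-3-methoxyphenyl]ethyl}-3-{2-[3,4-bis(benzyloxy)phenyl]ethyl}-4,5-dihydro-1,2-oxazole F6. Its N–O hydrogenolysis under the step 11 conditions (H2, Raney Ni, B(OH)3, aqueous MeOH) returns to the route at 17.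

3. Step 11. Several surface processes compete: incomplete saturation of C6=C7, reduction of the imine to the 1,3-amino alcohol before hydrolysis, hydrogenolysis of the allylic C5–O bond while the alkene is still present, and premature loss of benzyl groups. Fallback separating ring opening from alkene reduction without a heterogeneous catalyst: starting from 15, N–O cleavage with Mo(CO)6 in MeCN/H2O at reflux should give (5S)-7-[4-(benzyloxy)-3-methoxyphenyl]-1-[3,4-bis(benzyloxy)phenyl]-5-hydroxyhept-6-en-3-one F7 with the alkene intact. Diimide generated from KO2CN=NCO2K and AcOH in MeOH at rt then saturates C6=C7 without touching the ketone or the benzyl ethers and returns to the route at 17.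

**Further compounds**

F1 | step 8 | (4S)-4-ethenyl-2,2-dimethyl-1,3-dioxolane | CC1(C)OC[C@H](C=C)O1
F2 | step 8 | (5S)-3-{2-[3,4-bis(benzyloxy)phenyl]ethyl}-5-[(4R)-2,2-dimethyl-1,3-dioxolan-4-yl]-4,5-dihydro-1,2-oxazole | CC1(C)OC[C@H]([C@@H]2CC(CCc3ccc(OCc4ccccc4)c(OCc4ccccc4)c3)=NO2)O1
F3 | step 8 | (1R)-1-[(5S)-3-{2-[3,4-bis(benzyloxy)phenyl]ethyl}-4,5-dihydro-1,2-oxazol-5-yl]ethane-1,2-diol | OC[C@@H](O)[C@@H]1CC(CCc2ccc(OCc3ccccc3)c(OCc3ccccc3)c2)=NO1
F4 | step 10 | [(5S)-3-{2-[3,4-bis(benzyloxy)phenyl]ethyl}-4,5-dihydro-1,2-oxazol-5-yl]methyl 4-methylbenzenesulfonate | Cc1ccc(cc1)S(=O)(=O)OC[C@@H]1CC(CCc2ccc(OCc3ccccc3)c(OCc3ccccc3)c2)=NO1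
F5 | step 10 | [4-(benzyloxy)-3-methoxybenzyl]magnesium chloride | COc1cc(C[Mg]Cl)ccc1OCc1ccccc1
F6 | step 10 | (5R)-5-{2-[4-(benzyloxy)-3-methoxyphenyl]ethyl}-3-{2-[3,4-bis(benzyloxy)phenyl]ethyl}-4,5-dihydro-1,2-oxazole | COc1cc(CC[C@@H]2CC(CCc3ccc(OCc4ccccc4)c(OCc4ccccc4)c3)=NO2)ccc1OCc1ccccc1
F7 | step 11 | (5S)-7-[4-(benzyloxy)-3-methoxyphenyl]-1-[3,4-bis(benzyloxy)phenyl]-5-hydroxyhept-6-en-3-one (E/Z mixture) | COc1cc(C=C[C@@H](O)CC(=O)CCc2ccc(OCc3ccccc3)c(OCc3ccccc3)c2)ccc1OCc1ccccc1
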